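The disconnection is the bond between the homobenzylic CH2 of the two-carbon tether and the tertiary carbinol carbon C(CH3)(OH). That carbon is a methyl (E)-styryl carbinol, i.e. the 1,2-adduct of an (E)-4-arylbut-3-en-2-one, and the key step exploits the size difference between its CH3 and its flat CH=CH–aryl arm. In one pot, 4-vinyl-3,5-dimethylphenyl pivalate is hydroborated, transmetalated to the dialkylzinc and added under a chiral titanium bis(sulfonamide) diol catalyst to the Si face of the bis-silylated hydroquinone enone, forming the C–C bond and the only stereocentre together. The locally symmetric 3,5-dimethylphenol ring is formylated afterwards, then the silyl groups are removed.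

Key step: step 5

Remark: the o-hydroxystyryl tertiary carbinol of the target is treated as acid-labile (ionisation and closure to a 2H-chromene), so every step after the key step avoids acid. The chiral ligand is a purchasable catalyst and is not counted as a step.

Step 1
Reactants: 1 4-bromo-3,5-dimethylphenol
Product: 2 4-bromo-3,5-dimethylphenyl pivalate
Conditions: PivCl (1.2 equiv), Et3N (1.5 equiv), DMAP (5 mol%), CH2Cl2, 0 °C → rt
Reagents that add atoms: pivaloyl chloride, CC(C)(C)C(=O)Cl
Why: DMAP-catalysed O-acylation caps the phenol as a hindered aryl ester that should survive borane, dialkylzinc and Ti(OiPr)4 and can later be cleaved reductively beside aryl silyl ethers.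

Step 2
Reactants: 2 4-bromo-3,5-dimethylphenyl pivalate
Product: 3 4-ethenyl-3,5-dimethylphenyl pivalate
Conditions: vinyl-B(pin) (1.5 equiv), Pd(OAc)2 (2 mol%), SPhos (4 mol%), K3PO4 (2 equiv), toluene/H2O 10:1, 80 °C
Reagents that add atoms: vinylboronic acid pinacol ester, C=CB1OC(C)(C)C(C)(C)O1
Why: Suzuki–Miyaura coupling, in which the bulky electron-rich biarylphosphine should allow coupling at the di-ortho-methyl aryl bromide while the pivalate tolerates the phosphate base.

Step 3
Reactants: 4 2,5-dihydroxybenzaldehyde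
Product: 5 2,5-bis[(tert-butyldimethylsilyl)oxy]benzaldehyde
Conditions: TBSCl (2.4 equiv), imidazole (5 equiv), DMF, rt
Reagents that add atoms: tert-butyldimethylsilyl chloride, CC(C)(C)[Si](C)(C)Cl
Why: Imidazole-mediated silylation protects both hydroquinone oxygens as aryl silyl ethers, which are inert to organozinc and hydride reagents and removable at the end by fluoride without acid.

Step 4
Reactants: 5 2,5-bis[(tert-butyldimethylsilyl)oxy]benzaldehyde
Product: 6 (E)-4-{2,5-bis[(tert-butyldimethylsilyl)oxy]phenyl}but-3-en-2-one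
Conditions: Ph3P=CHC(O)CH3 (1.3 equiv), toluene, 90 °C
Reagents that add atoms: 1-(triphenyl-λ5-phosphanylidene)propan-2-one, CC(=O)C=P(c1ccccc1)(c1ccccc1)c1ccccc1
Why: Wittig olefination with a stabilised acyl ylide should give the (E)-enone under salt-free, base-free conditions that leave the aryl silyl ethers intact.

Step 5
Reactants: 3 4-ethenyl-3,5-dimethylphenyl pivalate; 6 (E)-4-{2,5-bis[(tert-butyldimethylsilyl)oxy]phenyl}but-3-en-2-one
Product: 9 4-[(3S,4E)-5-{2,5-bis[(tert-butyldimethylsilyl)oxy]phenyl}-3-hydroxy-3-methylpent-4-en-1-yl]-3,5-dimethylphenyl pivalate, via alkyldiethylborane 7 (not isolated), via dialkylzinc 8 (not isolated)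
Conditions: (i) 3 (4 equiv), Et2BH (from BH3·SMe2 + 2 Et3B), Et2O, 0 °C → rt, then vacuum; (ii) Et2Zn (neat), 0 °C, then volatiles off at 0.1 mmHg (twice, toluene chase); (iii) 6 (1 equiv), Ti(OiPr)4 (1.2 equiv), (1R,2R)-cyclohexane-1,2-diyl bis[(1S)-2-exo-hydroxycamphor-10-sulfonamide] (10 mol%), toluene, rt; aq NH4Cl
Reagents that add atoms: none
Why: Et2BH adds anti-Markovnikov to the vinyl group of 3 (the twisted 2,6-dimethylaryl group blocks the internal carbon), boron–zinc exchange with Et2Zn gives the salt-free primary dialkylzinc 8, and the chiral titanium bis(sulfonamide)diolate formed from Ti(OiPr)4 and the ligand binds the ketone of 6 and transfers one 2-arylethyl group to the carbonyl carbon in a 1,2-addition that closes no ring. The closest known reaction type is the titanium-promoted catalytic asymmetric addition of functionalised dialkylzincs, made by hydroboration and boron–zinc exchange, to methyl ketones and acyclic enones of the benzylideneacetone type. The new stereocentre is set by the ligand, which distinguishes the small CH3 from the flat (E)-CH=CH–aryl arm and should deliver the alkyl group to the Si face of the C=O to give the (S)-carbinol; this sense is expected for the (1R,2R)-diamine/(1S)-camphor series by analogy with aryl methyl ketones, and the mirror-image ligand is used if a model run shows the opposite sense. The step needs 1,2- over 1,4-addition, secured by the copper-free Ti/Zn system, and chemoselectivity for the ketone, secured by the inertness of dialkylzincs towards the pivalate and the aryl silyl ethers. Ethyl transfer is excluded by stripping Et3B and excess Et2Zn before 6 is added; only one alkyl group per zinc is transferred, hence the excess of 3.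

Step 6
Reactants: 9 4-[(3S,4E)-5-{2,5-bis[(tert-butyldimethylsilyl)oxy]phenyl}-3-hydroxy-3-methylpent-4-en-1-yl]-3,5-dimethylphenyl pivalate
Product: 10 4-[(3S,4E)-5-{2,5-bis[(tert-butyldimethylsilyl)oxy]phenyl}-3-hydroxy-3-methylpent-4-en-1-yl]-3,5-dimethylphenol
Conditions: DIBAL-H (4 equiv), CH2Cl2, −78 → −20 °C; aq Rochelle salt
Reagents that add atoms: none
Why: Reductive cleavage of the aryl ester by DIBAL-H (hydride addition, aryloxide expelled) should free only the ring-A phenol, since aryl silyl ethers, the disubstituted alkene and the tertiary aluminium alkoxide are inert at low temperature.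

Step 7
Reactants: 10 4-[(3S,4E)-5-{2,5-bis[(tert-butyldimethylsilyl)oxy]phenyl}-3-hydroxy-3-methylpent-4-en-1-yl]-3,5-dimethylphenol
Product: 12 3-[(3S,4E)-5-{2,5-bis[(tert-butyldimethylsilyl)oxy]phenyl}-3-hydroxy-3-methylpent-4-en-1-yl]-6-hydroxy-2,4-dimethylbenzaldehyde, via hydroxymethylphenol 11 (not isolated)
Conditions: MgCl2 (3 equiv), Et3N (6 equiv), (CH2O)n (8 equiv), THF, 65 °C; cold pH 6 phosphate buffer
Reagents that add atoms: paraformaldehyde (as formaldehyde), C=O
Why: Casnati–Skattebøl magnesium-mediated ortho-formylation, in which the magnesium phenoxide directs formaldehyde to the ortho carbon and a second formaldehyde oxidises the benzylic alkoxide by hydride transfer; the two ortho positions of the 4-alkyl-3,5-dimethylphenol are equivalent, so one regioisomer should form, and the silylated ring has no free OH to direct attack.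

Step 8
Reactants: 12 3-[(3S,4E)-5-{2,5-bis[(tert-butyldimethylsilyl)oxy]phenyl}-3-hydroxy-3-methylpent-4-en-1-yl]-6-hydroxy-2,4-dimethylbenzaldehyde
Product: 13 6-hydroxy-3-[(3S,4E)-5-(2,5-dihydroxyphenyl)-3-hydroxy-3-methylpent-4-en-1-yl]-2,4-dimethylbenzaldehyde
Conditions: TBAF (2.5 equiv), AcOH (2.5 equiv), degassed THF, 0 °C, Ar; pH 7 buffer, neutral silica
Reagents that add atoms: none
Why: Fluoride-mediated desilylation buffered with acetic acid should release the hydroquinone near neutrality, so that the tertiary allylic alcohol does not ionise, the hydroquinone is not oxidised and the stereocentre is untouched.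

Compound list
1 | 4-bromo-3,5-dimethylphenol | Cc1cc(O)cc(C)c1Br | starting material
2 | 4-bromo-3,5-dimethylphenyl pivalate | Cc1cc(OC(=O)C(C)(C)C)cc(C)c1Br | intermediate
3 | 4-ethenyl-3,5-dimethylphenyl pivalate | C=Cc1c(C)cc(OC(=O)C(C)(C)C)cc1C | intermediate
4 | 2,5-dihydroxybenzaldehyde | O=Cc1cc(O)ccc1O | starting material
5 | 2,5-bis[(tert-butyldimethylsilyl)oxy]benzaldehyde | O=Cc1cc(O[Si](C)(C)C(C)(C)C)ccc1O[Si](C)(C)C(C)(C)C | intermediate
6 | (E)-4-{2,5-bis[(tert-butyldimethylsilyl)oxy]phenyl}but-3-en-2-one | CC(=O)/C=C/c1cc(O[Si](C)(C)C(C)(C)C)ccc1O[Si](C)(C)C(C)(C)C | intermediate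
7 | diethyl{2-[2,6-dimethyl-4-(pivaloyloxy)phenyl]ethyl}borane (not isolated) | CCB(CC)CCc1c(C)cc(OC(=O)C(C)(C)C)cc1C | intermediate
8 | bis{2-[2,6-dimethyl-4-(pivaloyloxy)phenyl]ethyl}zinc (not isolated) | CC(C)(C)C(=O)Oc1cc(C)c(CC[Zn]CCc2c(C)cc(OC(=O)C(C)(C)C)cc2C)c(C)c1 | intermediate
9 | 4-[(3S,4E)-5-{2,5-bis[(tert-butyldimethylsilyl)oxy]phenyl}-3-hydroxy-3-methylpent-4-en-1-yl]-3,5-dimethylphenyl pivalate | CC(C)(C)C(=O)Oc1cc(C)c(CC[C@](C)(O)/C=C/c2cc(O[Si](C)(C)C(C)(C)C)ccc2O[Si](C)(C)C(C)(C)C)c(C)c1 | intermediate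
10 | 4-[(3S,4E)-5-{2,5-bis[(tert-butyldimethylsilyl)oxy]phenyl}-3-hydroxy-3-methylpent-4-en-1-yl]-3,5-dimethylphenol | Cc1cc(O)cc(C)c1CC[C@](C)(O)/C=C/c1cc(O[Si](C)(C)C(C)(C)C)ccc1O[Si](C)(C)C(C)(C)C | intermediate
11 | 4-[(3S,4E)-5-{2,5-bis[(tert-butyldimethylsilyl)oxy]phenyl}-3-hydroxy-3-methylpent-4-en-1-yl]-2-(hydroxymethyl)-3,5-dimethylphenol (as its magnesium salt, not isolated) | Cc1cc(O)c(CO)c(C)c1CC[C@](C)(O)/C=C/c1cc(O[Si](C)(C)C(C)(C)C)ccc1O[Si](C)(C)C(C)(C)C | intermediate
12 | 3-[(3S,4E)-5-{2,5-bis[(tert-butyldimethylsilyl)oxy]phenyl}-3-hydroxy-3-methylpent-4-en-1-yl]-6-hydroxy-2,4-dimethylbenzaldehyde | Cc1cc(O)c(C=O)c(C)c1CC[C@](C)(O)/C=C/c1cc(O[Si](C)(C)C(C)(C)C)ccc1O[Si](C)(C)C(C)(C)C | intermediate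
13 | 6-hydroxy-3-[(3S,4E)-5-(2,5-dihydroxyphenyl)-3-hydroxy-3-methylpent-4-en-1-yl]-2,4-dimethylbenzaldehyde | Cc1cc(O)c(C=O)c(C)c1CC[C@](C)(O)/C=C/c1cc(O)ccc1O | target

Total step count: 8.
Longest linear sequence: 6 steps (1 → 2 → 3 → 9 → 10 → 12 → 13, i.e. steps 1, 2, 5, 6, 7, 8; the branch from 4 through steps 3 and 4 is equally long).

Steps most likely to fail

Step 5. The catalyst may discriminate the two faces of the acyclic enone insufficiently, and the hindered 2-arylethyl group may transfer so slowly that residual ethyl transfer competes. The excess of zinc reagent also costs material. The fallback is a lithiation–borylation sequence that sets out from 6 and 3 and returns at 9. Enone 6 is reduced by Corey–Bakshi–Shibata reduction ((S)-Me-CBS, catecholborane, toluene, −78 °C, alkenyl as the large group) to (2R,3E)-4-{2,5-bis[(tert-butyldimethylsilyl)oxy]phenyl}but-3-en-2-ol F1. This is carbamoylated (iPr2NCOCl, Et3N, toluene, reflux) to the (2R,3E)-N,N-diisopropylcarbamate F2. Styrene 3 is hydroborated with pinacolborane ([Ir(cod)Cl]2/dppe, CH2Cl2, rt) to the linear pinacol boronate F3. Deprotonation of F2 (sBuLi, TMEDA, Et2O, −78 °C) should give the α-lithiated carbamate F4, which F3 traps at the α-carbon with retention as the boronate complex F5. On warming, the 2-arylethyl group migrates from boron to carbon with loss of the carbamate (1,2-metallate rearrangement, inversion at carbon) to the (R)-tertiary allylic pinacol boronate F6. Oxidation with NaBO3·4H2O (THF/H2O, rt) replaces boron by OH with retention and gives 9. Overall the 2-arylethyl group takes the place of the carbinol hydrogen of F1, so the (R)-alcohol leads to the (S)-carbinol and the enantiopurity is that of the reduction.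

Step 7. The tertiary allylic alcohol may ionise in the Lewis-acidic magnesium medium at reflux, aryl silyl groups may be lost to the methoxide formed, and hydroxymethylation at the position flanked by OH and CH3 may be slow. The fallback sets out from 10 and returns at 12. The free phenol of 10 is iodinated at one of its two equivalent ortho positions (I2, morpholine, CH2Cl2, 0 °C) to 4-[(3S,4E)-5-{2,5-bis[(tert-butyldimethylsilyl)oxy]phenyl}-3-hydroxy-3-methylpent-4-en-1-yl]-2-iodo-3,5-dimethylphenol F7. The iodide is then converted to the aldehyde by palladium-catalysed reductive carbonylation (Pd(PPh3)4, CO 1 atm, Bu3SnH by slow addition, THF, 50 °C), a neutral formylation that should give 12.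

Step 8. The liberated hydroquinone may be oxidised by air in the fluoride medium, and the tertiary allylic alcohol may ionise and close onto the ortho-OH during work-up or chromatography. The fallback sets out from 12 and returns at 13. Silyl-to-acetyl exchange (CsF, Ac2O, DMF, rt) acetylates each aryloxide as it forms, the ring-A phenol included, and should give 2-[(1E,3S)-5-(4-acetoxy-3-formyl-2,6-dimethylphenyl)-3-hydroxy-3-methylpent-1-en-1-yl]-1,4-phenylene diacetate F8. F8 can neither oxidise nor cyclise and is purified by chromatography. Lipase-catalysed alcoholysis (immobilised Candida antarctica lipase B, n-BuOH, MTBE, rt) then removes the three phenolic acetates at neutral pH, and 13 is obtained by filtration and evaporation.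

Further compounds
F1 | step 5 | (2R,3E)-4-{2,5-bis[(tert-butyldimethylsilyl)oxy]phenyl}but-3-en-2-ol | C[C@@H](O)/C=C/c1cc(O[Si](C)(C)C(C)(C)C)ccc1O[Si](C)(C)C(C)(C)C
F2 | step 5 | (2R,3E)-4-{2,5-bis[(tert-butyldimethylsilyl)oxy]phenyl}but-3-en-2-yl N,N-diisopropylcarbamate | C[C@@H](OC(=O)N(C(C)C)C(C)C)/C=C/c1cc(O[Si](C)(C)C(C)(C)C)ccc1O[Si](C)(C)C(C)(C)C
F3 | step 5 | 3,5-dimethyl-4-[2-(4,4,5,5-tetramethyl-1,3,2-dioxaborolan-2-yl)ethyl]phenyl pivalate | CC(C)(C)C(=O)Oc1cc(C)c(CCB2OC(C)(C)C(C)(C)O2)c(C)c1
F4 | step 5 | α-lithiated carbamate of F2 (Li in place of the carbinol H, configuration retained) | C[C@@]([Li])(OC(=O)N(C(C)C)C(C)C)/C=C/c1cc(O[Si](C)(C)C(C)(C)C)ccc1O[Si](C)(C)C(C)(C)C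
F5 | step 5 | lithium boronate complex of F4 and F3 (B in place of Li, configuration retained) | C[C@@]([B-]1(CCc2c(C)cc(OC(=O)C(C)(C)C)cc2C)OC(C)(C)C(C)(C)O1)(OC(=O)N(C(C)C)C(C)C)/C=C/c1cc(O[Si](C)(C)C(C)(C)C)ccc1O[Si](C)(C)C(C)(C)C.[Li+]
F6 | step 5 | 4-[(3R,4E)-5-{2,5-bis[(tert-butyldimethylsilyl)oxy]phenyl}-3-methyl-3-(4,4,5,5-tetramethyl-1,3,2-dioxaborolan-2-yl)pent-4-en-1-yl]-3,5-dimethylphenyl pivalate | CC(C)(C)C(=O)Oc1cc(C)c(CC[C@](C)(B2OC(C)(C)C(C)(C)O2)/C=C/c2cc(O[Si](C)(C)C(C)(C)C)ccc2O[Si](C)(C)C(C)(C)C)c(C)c1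
F7 | step 7 | 4-[(3S,4E)-5-{2,5-bis[(tert-butyldimethylsilyl)oxy]phenyl}-3-hydroxy-3-methylpent-4-en-1-yl]-2-iodo-3,5-dimethylphenol | Cc1cc(O)c(I)c(C)c1CC[C@](C)(O)/C=C/c1cc(O[Si](C)(C)C(C)(C)C)ccc1O[Si](C)(C)C(C)(C)C
F8 | step 8 | 2-[(1E,3S)-5-(4-acetoxy-3-formyl-2,6-dimethylphenyl)-3-hydroxy-3-methylpent-1-en-1-yl]-1,4-phenylene diacetate | CC(=O)Oc1cc(C)c(CC[C@](C)(O)/C=C/c2cc(OC(C)=O)ccc2OC(C)=O)c(C)c1C=O
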